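**Retrosynthetic overview**
1. Target 15 ⇒ tetra-MOM ether 14 by acetal hydrolysis. 14 ⇒ benzyl alcohol 11 + benzyl bromide 12 by a C–O disconnection (Williamson); both halves come from one aldehyde, 10.
2. 10 ⇒ 2,3-dibromo-4,5-dihydroxybenzaldehyde 9 ⇒ 5,6-dibromovanillin 8 ⇒ vanillin 6, by O-demethylation and two directed brominations.
3. Key C–C disconnection: the aryl–C(benzylic) bond of 6 ⇒ guaiacol phenolate (a vinylogous enolate) + glyoxylic acid. Aldol-type addition gives mandelic acid 4, and oxidative decarboxylation then gives 6.
4. No ring is formed. Both benzene rings come intact from guaiacol.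

Assumption: the target SMILES has no stereocentre and the molecule is achiral, so there is no enantiomer to select. The only stereocentres on the way (in 3 and 4) are formed without control and are erased in step 2.

**Step 1**
Reactants: 1 guaiacol (2-methoxyphenol, 1.8 equiv, excess recovered); 2 glyoxylic acid (50 % aq. solution)
Product: 4 (±)-4-hydroxy-3-methoxymandelic acid, via para-dienone aldol adduct 4-[carboxy(hydroxy)methyl]-2-methoxycyclohexa-2,5-dien-1-one 3 (not isolated)
Conditions: aq NaOH (1 equiv per acidic OH), H2O, 0 → 30 °C, 24 h; HCl to pH 6, toluene wash (removes 1); HCl to pH 1–2, EtOAc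
Reagents that add atoms: none
Why: The phenolate of 1 is a vinylogous enolate whose para carbon adds to the very electrophilic aldehyde carbonyl of glyoxylate in an intermolecular aldol-type addition (phenolate hydroxyalkylation), dienone 3 re-aromatises by tautomerisation, para beats the one free ortho site through sterics and carboxylate/phenolate repulsion, excess 1 suppresses double addition, and the new carbinol centre is racemic and disappears in step 2.

**Step 2**
Reactants: 4 (±)-4-hydroxy-3-methoxymandelic acid
Product: 6 vanillin (4-hydroxy-3-methoxybenzaldehyde), via 4-hydroxy-3-methoxyphenylglyoxylic acid 5 (not isolated)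
Conditions: air (O2) sparge, CuSO4·5H2O (5 mol %), 2 M aq NaOH, 95 °C, 6 h; then HCl to pH 2–3, 60 °C
Reagents that add atoms: none
Why: Cu(II)/O2 dehydrogenates the benzylic α-hydroxy acid to the arylglyoxylic acid 5, which loses CO2 on acidification because of its p-hydroxyaryl group (oxidative decarboxylation), leaving the carbon brought in by glyoxylic acid as the ring aldehyde.

**Step 3**
Reactants: 6 vanillin
Product: 7 5-bromovanillin (3-bromo-4-hydroxy-5-methoxybenzaldehyde)
Conditions: Br2 (1.05 equiv), AcOH, rt, 2 h; ice-water, filter
Reagents that add atoms: bromine, BrBr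
Why: In this electrophilic aromatic bromination the free OH is the dominant director, and with its para site (CHO) and one ortho site (OMe) occupied, only the remaining ortho carbon reacts.

**Step 4**
Reactants: 7 5-bromovanillin
Product: 8 5,6-dibromovanillin (2,3-dibromo-4-hydroxy-5-methoxybenzaldehyde)
Conditions: Br2 (1.5 equiv), Fe powder (10 mol %), AcOH, 25 → 60 °C, 6 h; aq NaHSO3, filter, recrystallise (AcOH)
Reagents that add atoms: bromine, BrBr
Why: In this FeBr3-catalysed electrophilic aromatic bromination all ortho/para sites of OH are filled, so OMe directs to its para carbon next to the first bromine, while the other free CH is squeezed between CHO and OMe, which gives the contiguous 2,3-dibromo pattern.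

**Step 5**
Reactants: 8 5,6-dibromovanillin
Product: 9 2,3-dibromo-4,5-dihydroxybenzaldehyde
Conditions: AlCl3 (1.3 equiv), pyridine (4.5 equiv), CH2Cl2, reflux, 24 h, N2; then 2 M HCl
Reagents that add atoms: none
Why: Al(III) chelates the phenolate and the neighbouring OMe in a five-membered ring, so the activated methyl is removed by pyridine in an SN2 step (Lewis-acid-assisted O-demethylation of an o-hydroxyanisole) under conditions that leave CHO and both C–Br bonds alone.

**Step 6**
Reactants: 9 2,3-dibromo-4,5-dihydroxybenzaldehyde
Product: 10 2,3-dibromo-4,5-bis(methoxymethoxy)benzaldehyde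
Conditions: MOMCl (3 equiv), K2CO3 (4 equiv), acetone, 0 °C → rt, 8 h
Reagents that add atoms: chloromethyl methyl ether (MOMCl), COCCl
Why: O-alkylation of both acidic phenolates by the highly reactive α-chloro ether installs acetal protecting groups that are inert to hydride, Appel and NaH conditions and can later be removed without hydrogenolysis or strong Lewis acids, which would attack C–Br or benzylic C–O bonds.

**Step 7**
Reactants: 10 2,3-dibromo-4,5-bis(methoxymethoxy)benzaldehyde
Product: 11 [2,3-dibromo-4,5-bis(methoxymethoxy)phenyl]methanol
Conditions: NaBH4 (0.5 equiv), MeOH–THF 1:1, 0 °C, 30 min; H2O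
Reagents that add atoms: none
Why: Borohydride reduction is chemoselective for the aldehyde, and aryl bromides and MOM acetals are untouched.

**Step 8**
Reactants: 11 [2,3-dibromo-4,5-bis(methoxymethoxy)phenyl]methanol (about half of the batch)
Product: 12 2,3-dibromo-1-(bromomethyl)-4,5-bis(methoxymethoxy)benzene
Conditions: CBr4 (1.25 equiv), PPh3 (1.3 equiv), CH2Cl2, 0 °C, 1 h
Reagents that add atoms: carbon tetrabromide, BrC(Br)(Br)Br
Why: The Appel reaction turns the primary benzylic alcohol into the bromide by SN2 on the alkoxyphosphonium ion under essentially neutral conditions, so the acid-labile MOM groups survive.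

**Step 9**
Reactants: 11 [2,3-dibromo-4,5-bis(methoxymethoxy)phenyl]methanol; 12 2,3-dibromo-1-(bromomethyl)-4,5-bis(methoxymethoxy)benzene (1.05 equiv)
Product: 14 bis[2,3-dibromo-4,5-bis(methoxymethoxy)benzyl] ether, via sodium [2,3-dibromo-4,5-bis(methoxymethoxy)phenyl]methanolate 13 (not isolated)
Conditions: NaH (1.2 equiv), THF, 0 °C, 30 min; then 12, n-Bu4NI (10 mol %), 0 °C → rt, 12 h
Reagents that add atoms: sodium hydride, [Na+].[H-] (its sodium stays only in intermediate 13, not in 14)
Why: In this Williamson ether synthesis a primary alkoxide displaces bromide from a primary benzylic bromide (SN2, iodide-catalysed) with no elimination pathway and no base-sensitive group present.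

**Step 10**
Reactants: 14 bis[2,3-dibromo-4,5-bis(methoxymethoxy)benzyl] ether
Product: 15 bis(2,3-dibromo-4,5-dihydroxybenzyl) ether (target)
Conditions: 6 M aq HCl–THF (1:4), 40 °C, 4–6 h, argon; EtOAc extraction, alcohol-free chromatography or crystallisation
Reagents that add atoms: none
Why: Acid-catalysed acetal hydrolysis frees the four phenols, while the central dialkyl ether persists because two bromines per ring disfavour the benzylic cation/quinone methide and no alcohol solvent is present to exchange with it.

**Compound list**
1 | guaiacol (2-methoxyphenol) | COc1ccccc1O | starting material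
2 | glyoxylic acid | O=CC(=O)O | starting material
3 | 4-[carboxy(hydroxy)methyl]-2-methoxycyclohexa-2,5-dien-1-one (transient, stereoisomer mixture) | O=C1C=CC(C(O)C(=O)O)C=C1OC | intermediate
4 | (±)-4-hydroxy-3-methoxymandelic acid | COc1cc(C(O)C(=O)O)ccc1O | intermediate
5 | 4-hydroxy-3-methoxyphenylglyoxylic acid | COc1cc(C(=O)C(=O)O)ccc1O | intermediate
6 | vanillin | COc1cc(C=O)ccc1O | intermediate
7 | 5-bromovanillin (3-bromo-4-hydroxy-5-methoxybenzaldehyde) | COc1cc(C=O)cc(Br)c1O | intermediate
8 | 5,6-dibromovanillin (2,3-dibromo-4-hydroxy-5-methoxybenzaldehyde) | COc1cc(C=O)c(Br)c(Br)c1O | intermediate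
9 | 2,3-dibromo-4,5-dihydroxybenzaldehyde | Oc1cc(C=O)c(Br)c(Br)c1O | intermediate
10 | 2,3-dibromo-4,5-bis(methoxymethoxy)benzaldehyde | COCOc1cc(C=O)c(Br)c(Br)c1OCOC | intermediate
11 | [2,3-dibromo-4,5-bis(methoxymethoxy)phenyl]methanol | COCOc1cc(CO)c(Br)c(Br)c1OCOC | intermediate
12 | 2,3-dibromo-1-(bromomethyl)-4,5-bis(methoxymethoxy)benzene | COCOc1cc(CBr)c(Br)c(Br)c1OCOC | intermediate
13 | sodium [2,3-dibromo-4,5-bis(methoxymethoxy)phenyl]methanolate | [Na+].[O-]Cc1cc(OCOC)c(OCOC)c(Br)c1Br | intermediate
14 | bis[2,3-dibromo-4,5-bis(methoxymethoxy)benzyl] ether | COCOc1cc(COCc2cc(OCOC)c(OCOC)c(Br)c2Br)c(Br)c(Br)c1OCOC | intermediate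
15 | bis(2,3-dibromo-4,5-dihydroxybenzyl) ether (achiral) | Oc1cc(COCc2cc(O)c(O)c(Br)c2Br)c(Br)c(Br)c1O | target

**Total step count:** 10. **Longest linear sequence:** 10 (steps 1–10; 11 is used twice, once directly and once via 12).

**Three steps most likely to fail**

Step 10. Once the para-OH is free, acid can solvolyse the p-hydroxybenzyl ether to the benzyl alcohol or its methyl ether, and the liberated formaldehyde can condense with the catechol. The fallback removes acid from the end game.
- It sets out from 9. Acetylation (Ac2O, pyridine, 0 °C → rt) gives 4,5-diacetoxy-2,3-dibromobenzaldehyde F1.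
- Reductive homo-etherification of this electron-poor aldehyde (Et3SiH 1.2 equiv, BiBr3 5 mol %, MeCN, rt) gives bis(4,5-diacetoxy-2,3-dibromobenzyl) ether F2.
- The four aryl acetates are removed by transesterification (K2CO3, degassed MeOH–THF, 0 °C, argon, then cold dilute HCl to pH 4). An alkoxide is too poor a leaving group for quinone methide formation under these conditions.
- The fallback comes back to the route at 15.

Step 4. The second bromination acts on a deactivated ring and competes with ipso-bromodeformylation and incomplete conversion. The fallback reverses the order of the two brominations, so that each is driven by a strong director.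
- It sets out from 6. Acetylation (Ac2O, pyridine) gives vanillin acetate F3.
- With the phenol masked, OMe directs bromine to its para position (Br2, KBr, H2O, rt), giving 6-bromovanillin acetate F4.
- Acid hydrolysis (6 M HCl, reflux) gives 6-bromovanillin F5.
- Br2 in AcOH at rt then brominates ortho to the free OH, and the fallback comes back to the route at 8.

Step 1. Ortho isomer, bis-adduct and Cannizzaro loss of glyoxylate lower the yield, and the product is very water-soluble. The fallback blocks the ortho site and changes the C–C bond-forming reaction.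
- It sets out from 1. Ortho-selective bromination (Br2, t-BuNH2, toluene, −70 °C) gives 2-bromo-6-methoxyphenol F6.
- A phenolic Mannich reaction (37 % aq CH2O, 40 % aq Me2NH, EtOH, reflux) can now only go para, giving 2-bromo-4-[(dimethylamino)methyl]-6-methoxyphenol F7.
- Sommelet-type oxidation with hexamethylenetetramine in refluxing aq AcOH, then HCl, converts the benzylamine into the aldehyde.
- The fallback comes back to the route at 7.

**Further compounds**
F1 | step 10 | 4,5-diacetoxy-2,3-dibromobenzaldehyde | CC(=O)Oc1cc(C=O)c(Br)c(Br)c1OC(C)=O
F2 | step 10 | bis(4,5-diacetoxy-2,3-dibromobenzyl) ether | CC(=O)Oc1cc(COCc2cc(OC(C)=O)c(OC(C)=O)c(Br)c2Br)c(Br)c(Br)c1OC(C)=O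
F3 | step 4 | vanillin acetate (4-formyl-2-methoxyphenyl acetate) | COc1cc(C=O)ccc1OC(C)=O
F4 | step 4 | 6-bromovanillin acetate (5-bromo-4-formyl-2-methoxyphenyl acetate) | COc1cc(C=O)c(Br)cc1OC(C)=O
F5 | step 4 | 6-bromovanillin (2-bromo-4-hydroxy-5-methoxybenzaldehyde) | COc1cc(C=O)c(Br)cc1O
F6 | step 1 | 2-bromo-6-methoxyphenol | COc1cccc(Br)c1O
F7 | step 1 | 2-bromo-4-[(dimethylamino)methyl]-6-methoxyphenol | COc1cc(CN(C)C)cc(Br)c1O
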